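The earlier runs and the new flask are calculated with constants of no real substance; noise was put on by code.

**A tempting rule.** The pitfall in a dosing series is to read the reagent charge as the loss itself. I wanted the share of target among the finished products of four flasks, each stopped at 2.5 d.

| flask | solid substrate | reagent | remark | time |
|---|---|---|---|---|
| Saturday's | 34 mM | 3 mM (fed, over 20 h) | run made earlier; the fed solution adds 0.20 times the starting volume |  |
| eta | 23 mM | 3.00 mM (fed, over 20 h) | the fed solution adds 0.20 times the starting volume | 2.5 d |
| gamma | 23 mM | 6.00 mM (fed, over 20 h) | the fed solution adds 0.20 times the starting volume | 2.5 d |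
| theta | 23 mM | 15.0 mM (fed, over 20 h) | the fed solution adds 0.20 times the starting volume | 2.5 d |
| epsilon | 23 mM | 30.0 mM (fed, over 20 h) | the fed solution adds 0.20 times the starting volume | 2.5 d |

Saturday's run (percent of the solid substrate charged)

| time / h | target / % | side product A / % |
|---|---|---|
| 2.00 | 0.4 | 0 |
| 5.00 | 2.8 | 0.1 |
| 10.0 | 8.1 | 0 |
| 15.0 | 13.9 | 0.7 |
| 20.0 | 18.8 | 0.2 |

(readings scatter by 0.3 percentage points)

- share of target in all that became target or side product A or side product B for eta, gamma, theta, epsilon, in this order
- the shape of the row from first to last (rises all the way / falls, then rises / rises, then falls / falls all the way / hardly changes)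

- amounts are per litre of the starting volume; all of the dose is in the solution fed
- solid substrate is a solid; its amount is given per volume of the solution
- the numbers in the tables scatter with a standard deviation of 0.3 percentage points
- reactions considered so far: starting material <-> intermediate A; starting material + reagent -> intermediate B; intermediate B -> intermediate C; intermediate A -> target; reagent + intermediate C -> side product A; intermediate C -> side product B; solid substrate <-> starting material
- at the start none of the solid substrate is in solution
- "hardly changes" means that all values lie within two and a half points (for a concentration: within two and a half percent of the largest)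

**The ceiling.** My bench rule counted charges. Each starting material lost to intermediate B takes at least one reagent, so reagent acts as the limiting reagent of the loss. For eta, reagent charge over solid charge is 13.0%, and I called this ratio the ceiling. A fully finished eta should therefore keep a share of at least 87.0%. The same ratio gave 26.1% for gamma and 65.2% for theta.

**Where it stops.** In epsilon the ratio is 1.30, so the reagent charge is larger than the solid charge and the rule sets no floor. I turned to rates. In Saturday's run, target grew by about 0.364 mM h⁻¹ late on, while reagent entered at 0.150 mM h⁻¹, and side product A at 20.0 h read 0.2%, within the scatter. Epsilon's feed of 1.50 mM h⁻¹ is faster than that reading of target growth. The scheme's route to target uses no reagent, but the attack on starting material does, so I expected the comparison to worsen with dose. I committed to a falling row, with eta, gamma and theta above their floors.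

**The forecast.** The forecast gave 89%, 78%, 55% and 35%, shape falls all the way, reasoning from “at most one substrate per reagent”.

**The result.** The flasks gave 98.4%, 96.8%, 91.4% and 82.2%, and the row falls all the way.

    starting material ⇌ intermediate A (K = 5.10, k = 1.00 × 10⁻⁵ s⁻¹)
    starting material + reagent → intermediate B (k = 1.80 × 10⁻⁴ L mol⁻¹ s⁻¹)
    intermediate B → intermediate C (k = 6.30 × 10⁻⁵ s⁻¹)
    intermediate A → target (k = 2.10 × 10⁻⁴ s⁻¹)
    reagent + intermediate C → side product A (k = 2.40 × 10⁻⁴ L mol⁻¹ s⁻¹)
    intermediate C → side product B (k = 7.00 × 10⁻⁶ s⁻¹)
    solid substrate ⇌ starting material, rate k7*(cs7 - [starting material]) while solid is left; crystals form when [starting material] > cs7 (solubility = 9.60 mM, k = 2.80 × 10⁻⁴ s⁻¹)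

**Ceiling used.** Epsilon still held 78% of its reagent charge at 2.50 d. At 2.50 d, eta's side products A and B together stood at 1.27% of the solid charged, which is 0.0975 of its ceiling, while 17.0% of that charge was still starting material. Epsilon's side products A and B together stood at 14.7% of the solid charged, which is 0.112 of its ceiling of 1.30, while 9.12% of that charge was still starting material.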